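The numbers of this flask were set for the occasion.

In epsilon, free catalyst cannot pile up while impurity stands at its charge: against that charge it lasts 0.233 s, far shorter than the lifetime 108 s of the precatalyst that releases it. Here are the two flasks, one hot and one cold.

- gamma: substrate 1.5 M; precatalyst 1.5 mM; impurity 0.48 mM; temperature 55 °C; time 80 s
- epsilon: substrate 1.5 M; precatalyst 1.5 mM; impurity 0.48 mM; temperature 25 °C; time 80 s

    isomer of the product + free catalyst ⇌ substrate + free catalyst, rate k1*[free catalyst]*[isomer of the product] forward; the back reaction follows from the equilibrium constant (k1 = 6.38 M⁻¹ s⁻¹, Ea1 = 39.0 kJ mol⁻¹)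
    substrate ⇌ target (K2 = 1.04, k2 = 0.0377 s⁻¹, Ea2 = 86.0 kJ mol⁻¹, ΔH2 = −22.0 kJ mol⁻¹)
    target + free catalyst ⇌ isomer of the product + free catalyst, rate k3*[free catalyst]*[target] forward; the back reaction follows from the equilibrium constant (K3 = 2.57, k3 = 11.5 M⁻¹ s⁻¹, Ea3 = 52.0 kJ mol⁻¹, ΔH3 = −5.00 kJ mol⁻¹)
    precatalyst → free catalyst (k4 = 0.00923 s⁻¹, Ea4 = 83.0 kJ mol⁻¹)
    free catalyst + impurity → spent catalyst (k5 = 8940 M⁻¹ s⁻¹, Ea5 = 24.0 kJ mol⁻¹)
    (constants at 25 °C)

- at 25 °C the constants are as listed, elsewhere as the activation energies and enthalpies make them

- the flask that comes out highest in amount of target, in percent of the substrate charged, or "all alike" when all lie within 1.5 percentage points (gamma / epsilon / all alike)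
- target at the end, in percent of the substrate charged, gamma
- target at the end, in percent of the substrate charged, epsilon

Take the bench rule first: a reversible step is finished after 5 half-lives. In epsilon, substrate and target relax into each other with a half-life of 9.37 s, both ways together, so the run holds 8.53 of them. You would write target at K2/(1 + K2) = 51.0 %, where K2 is the constant of that step.

The rule covers that pair, and it stops working once free catalyst carries target on into isomer of the product. Call the catalyst lag, t_L, the time the precatalyst needs to release as much catalyst as the impurity charge takes up, ln(c_PC/(c_PC − c_Y))/k4, with c for the charges and k4 for the release constant. With c_Y/c_PC = 0.320, it is 41.8 s in epsilon, about half of the run.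

In gamma, k4 is larger by a factor of 21.3, so the lag shrinks to 1.96 s. The 1.02 mM of catalyst that survives then gives target a half-life of 8.68 s by the forward step alone, and gamma has 8.99 such half-lives. I therefore put gamma at full balance, 18.9 % target. In epsilon, catalyst has 38.2 s after the lag and starts low, so I expect target somewhat under the rule's figure, by an amount this reckoning does not give, and still above gamma's figure.

The forecast says epsilon, with 18.9 % in gamma and 47 % in epsilon; its ground: “Before any catalyst is free, the impurity scavenges it”.

The simulation gives epsilon, with 18.9 % in gamma and 46.8 % in epsilon, so the forecast held. In epsilon, isomer of the product stands at 0.419 % after 40.0 s, a reading taken just inside the lag, and at 8.60 % after 80.0 s.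

Now cut the impurity of epsilon to 1.9 × 10⁻⁴ M, all else held. The lag becomes 14.7 s, which leaves 65.3 s of catalyst time, longer than epsilon's 38.2 s, so you expect more isomer and less target. That flask ends with 23.8 % isomer of the product and 39.3 % target.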